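## The problem

The target is a 2-hydroxychroman-4-one. Ring A is the benzo ring C4a–C8a and ring B the pyranone O1–C4; C5 carries a heptyl group and C7 a phenol. C2 is joined through one methylene to ring C, a benzoic acid numbered here C1' (methylene), C2' (CO2H), C3' and C5' (phenols).

The skeleton is a linear, polyketide-like chain: two resorcinol rings separated by the unit C4–C3–C2–CH2, which is a 1,3-diketone in oxidation level and sits in the target as its cyclic hemiketal with the C8a oxygen. The only stereocentre is this hemiketal carbon, C2 (R). Nothing else in the molecule can direct it, and it can invert by ring opening to the achiral diketone. It therefore has to be set in the last operations, under lattice control and not by a kinetic asymmetric reaction.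

Three groups are fragile. The hemiketal loses water to the chromone under acid. Ring C is an orsellinic-type acid that decarboxylates when heated or acidified and can add to the C2 carbonyl. The electron-rich phenols rule out oxidants. A free 1,3-diketone cannot be carried through the synthesis either, because beside an alkyne or an ortho-hydroxyaryl ketone it cyclises, so C2 has to travel as a ketal.

The enabling feature is that rings A and C are the same motif. In each, an acyl-bearing carbon (C4a with the C4 carbonyl; C2' with the carboxyl) lies between an oxygen-bearing carbon (C8a; C3') and a carbon-substituted carbon (C5 with heptyl; C1' with the methylene), with the second oxygen para to the acyl group (C7; C5'). Such a 2-acyl-3-alkylresorcinol is the formal adduct of an acetylenic carbonyl compound and a 1,3-dioxygenated butadiene, so both arenes can be raised in one operation from a single acyclic diyne.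

## Retrosynthesis

**The stereocentre.** No skeletal bond is cut. Target 22 is traced to its crystalline salt 21 with the chiral tertiary amine 19, and 21 to the racemic acid 18. Any earlier kinetic control of C2 would be lost in the first solution in which the ring opens to the diketo acid 20. Setting C2 last, by letting one diastereomeric salt crystallise while the other equilibrates through 20, is the only placement that survives. The forward step needs a lattice that takes up only the (2R)-carboxylate, and the salt break needs to be cold and brief.

**The carboxyl group and the hemiketal.** Cutting the O–benzyl bond leads from 18 to benzyl ester 17. Cutting the C2–O1 bond and restoring the dioxolane at C2 leads from 17, through diketone 16, to ketal 15. The ester is kept through the acidic step because a free acid ortho to the side chain could decarboxylate or add to C2, whereas its later removal by hydrogenolysis is neutral. Ketal 15 has no stereocentre and no labile hemiketal. The forward hydrolysis must stop at the hydrate level of C2 and not run on to the chromone.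

**The two arenes.** In 15, ring A is cut at C4a–C8a and C5–C6 and ring C at C2'–C3' and C1'–C6'. This removes eight of the twelve aromatic carbons and all four phenol oxygens at once and leads to the acyclic diynone ester 10 and two molecules of diene 13. The neighbouring cuts (acylation of a preformed alkylresorcinol, or aldol closure of a polycarbonyl chain) would treat the rings one at a time and need different chemistry for the ketone on ring A and the carboxyl on ring C. The cycloaddition cut uses one reaction for both, because an ynone and an ynoate are both dienophiles. Precursor 10 has a straight 25-carbon skeleton, no carbocycle and no stereocentre. The forward reaction must be regioselective at both alkynes and go to completion at the slower ynoate. The dioxolane at C2 keeps the two dienophiles electronically separate and prevents a 1,3-diketone from forming.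

**The chain ends of 10.** The benzyl–oxygen bond is cut first, giving acid 9. The bond between the ketone carbon C4 and its alkyne carbon is cut next, giving the N-methoxy-N-methylamide 7 and non-1-yne 8. The ynone is made while the carboxyl is a free acid on purpose. As its lithium salt the ynoate is neither a competing electrophile nor acidic at its propargylic methylene, whereas a benzyl ynoate would compete with the amide for the acetylide. Esterification after the ynone exists needs only a weak base. Both fragments are simple; the forward addition must stop at the ketone.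

**The carboxyl carbon and the amide.** The bond between the carboxyl carbon and the alkyne terminus of 7 is cut to give terminal alkyne 6 (a C–H carboxylation in the forward sense). The amide C–N bond is cut to give methyl ester 5. Carboxylating at the amide stage, before the ynone is present, means the carbonate base never meets an enolisable ynone that could eliminate toward the ketal or isomerise.

**The masked diketone core.** Removing the dioxolane from 5 gives β-keto ester 4. Cutting the bond between its ketone carbon and the α-carbon gives but-3-ynoic acid 1 and Meldrum's acid 2, joined in the forward sense through the acyl derivative 3. This supplies the terminal alkyne, the future C2 and the future C3/C4 carbons in one step from two commercial compounds. The forward sequence must ketalise the propargyl ketone before it can isomerise.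

**The diene.** Diene 13 is traced by two O-silylations through silyl enol ether 12 to methyl acetoacetate 11. It is prepared and distilled shortly before use.

## Roads not taken

**Alternative 1: aldol aromatisation of a diketo-dioxinone to ring C.**
- Cut: only ring C is disconnected, at C1'–C2', back to the chain compound 6-[5-[7-(benzyloxy)-5-heptyl-4-oxo-4H-chromen-2-yl]-2,4-dioxopentyl]-2,2-dimethyl-4H-1,3-dioxin-4-one A1.
- Forward key step: with an amine base and then acid, the dioxinone α-carbon adds to the distal ketone and water is lost, giving the benzodioxinone 5-[(7-benzyloxy-5-heptyl-4-oxo-4H-chromen-2-yl)methyl]-7-hydroxy-2,2-dimethyl-4H-1,3-benzodioxin-4-one A2.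
- Merits: the aromatisation runs at room temperature, its regiochemistry is fixed by the chain, and the acid and ortho-phenol of ring C emerge already protected. In mildness and reliability of the ring-forming event it is better than a thermal cycloaddition on a sluggish ynoate.
- Weak points: ring A and the chromone have to be built beforehand by separate chemistry. A1 has three acidic methylenes, among them the one on the chromone, so misdirected closures are possible. Above all, A2 has C2 at the chromone level: the target then requires adding water across C2=C3, which is thermodynamically uphill, and opening the benzodioxinone with hydroxide.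
- Comparison: the chosen plan offers one reaction for both rings and arrival at C2 as a ketal, from which the hemiketal follows by hydrolysis alone.

**Alternative 2: Catellani three-component assembly of the ring A substituents.**
- Cut: the C5–heptyl bond and the C4a–C4 bond; no ring is formed.
- Forward key step: 2,4-bis(benzyloxy)-1-iodobenzene A3, 1-iodoheptane A4 and the ring-C-bearing alkyne benzyl 2,4-bis(benzyloxy)-6-[(2-ethynyl-1,3-dioxolan-2-yl)methyl]benzoate A5 combine under Catellani conditions (palladium diacetate, a strained bicyclic alkene as transient mediator, carbonate base). Ortho alkylation and ipso alkynylation give benzyl 2,4-bis(benzyloxy)-6-[[2-[(2,4-bis(benzyloxy)-6-heptylphenyl)ethynyl]-1,3-dioxolan-2-yl]methyl]benzoate A6.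
- Merits: modular (the alkyl iodide can be varied), no forcing pericyclic step, and fully benzylated, robust intermediates. In flexibility and ease of handling it is better than the chosen plan.
- Weak points: ring C must already be complete in A5, a pentasubstituted benzoate with a propargylic ketal that needs its own multistep synthesis. Direct alkynylation without alkylation competes in the key step. A6 still needs a regioselective hydration of the alkyne to place the carbonyl at C4 in the presence of the ketal, followed by a fivefold debenzylation.
- Comparison: the chosen plan needs neither arene in advance and delivers the C4 carbonyl directly.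

**Alternative 3: aryne insertion into a chromonylacetate.**
- Cut: the C1'–CH2 bond and the bond from C2' to the carboxyl carbon.
- Forward key step: the aryne released by fluoride from 3,5-bis(benzyloxy)-2-(trimethylsilyl)phenyl trifluoromethanesulfonate A7 inserts into the CH2–CO2Bn bond of benzyl 2-[7-(benzyloxy)-5-heptyl-4-oxo-4H-chromen-2-yl]acetate A8. The product is benzyl 2,4-bis(benzyloxy)-6-[[7-(benzyloxy)-5-heptyl-4-oxo-4H-chromen-2-yl]methyl]benzoate A9.
- Merits: a late, convergent union that sets the ortho methylene/carboxyl pair in one step; the alkoxy group next to the aryne predicts the right orientation. It is more convergent than the linear chain assembly chosen here and avoids alkynyl ketone intermediates.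
- Weak points: acyl-alkylation of arynes is established for β-keto esters and malonates. Here an alkoxycarbonyl group would have to migrate from a carbon whose second activator is only a vinylogous carbonyl, so simple α-arylation, a second arylation of the more acidic product methylene and attack through chromone C3 all compete. A7 and A8 each need several steps. As in Alternative 1, the chromone still has to be hydrated at the end.
- Comparison: the chosen plan offers a key reaction of known type on both dienophile classes and the correct oxidation level at C2.

Key step: step 9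

Assumptions:
- The C2 hemiketal can invert by ring opening to the diketone. This is assumed to be slow in the solid and in cold, neutral solution, so that the (2R) compound can be handled once it has been obtained as a crystalline salt.
- Which enantiomer of the amine pairs with the (2R)-acid in the less soluble salt cannot be predicted. The enantiomer of 19 that does so is used in step 12.

## Steps

Step 1
Reactants: 1 but-3-ynoic acid; 2 2,2-dimethyl-1,3-dioxane-4,6-dione (Meldrum's acid)
Product: 4 methyl 3-oxohex-5-ynoate, via acyl Meldrum's acid 3 (not isolated)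
Conditions: DCC, DMAP, CH2Cl2, 0 °C to rt; filter, dilute acid wash; then MeOH, reflux
Reagents that add atoms: methanol, CO
Why: Acylation of Meldrum's acid followed by alcoholysis, the standard route from a carboxylic acid to a β-keto ester: carbodiimide activation lets the acidic C5 of 2 take up the but-3-ynoyl group, and boiling methanol opens 3 with loss of acetone and CO2; the DMAP is buffered by the acidic 2 and 3, which should hold back propargyl-to-allenyl isomerisation.

Step 2
Reactants: 4 methyl 3-oxohex-5-ynoate
Product: 5 methyl 2-[2-(prop-2-yn-1-yl)-1,3-dioxolan-2-yl]acetate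
Conditions: Me3SiOCH2CH2OSiMe3, Me3SiOTf (cat.), CH2Cl2, −78 to −20 °C; pyridine quench
Reagents that add atoms: 1,2-bis(trimethylsilyloxy)ethane, C[Si](C)(C)OCCO[Si](C)(C)C
Why: Me3SiOTf-catalysed ketalisation with the bis(silyl) ether of the diol runs cold and without free water or strong protic acid, so the propargyl ketone should be masked before it can isomerise; the ester carbonyl does not compete.

Step 3
Reactants: 5 methyl 2-[2-(prop-2-yn-1-yl)-1,3-dioxolan-2-yl]acetate
Product: 6 N-methoxy-N-methyl-2-[2-(prop-2-yn-1-yl)-1,3-dioxolan-2-yl]acetamide
Conditions: MeNH(OMe)·HCl, iPrMgCl (excess), THF, −20 to 0 °C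
Reagents that add atoms: N,O-dimethylhydroxylamine hydrochloride, CNOC.Cl
Why: Direct aminolysis of the ester by the magnesium amide of N,O-dimethylhydroxylamine (Weinreb amide formation); the excess Grignard reagent also deprotonates the alkyne, which is restored on work-up, and the low temperature keeps the ester from enolising toward the ketal.

Step 4
Reactants: 6 N-methoxy-N-methyl-2-[2-(prop-2-yn-1-yl)-1,3-dioxolan-2-yl]acetamide
Product: 7 4-[2-[2-[methoxy(methyl)amino]-2-oxoethyl]-1,3-dioxolan-2-yl]but-2-ynoic acid
Conditions: AgI (cat.), Cs2CO3, CO2 (1 atm), DMF, 50 °C; then cold 1 M HCl to pH 3, EtOAc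
Reagents that add atoms: carbon dioxide, O=C=O
Why: Silver-catalysed C–H carboxylation of a terminal alkyne: carbonate and AgI give the silver acetylide, which takes up CO2; neither the amide nor the dioxolane has a proton acidic enough for carbonate, and cold dilute acid should free the acid without touching the ketal.

Step 5
Reactants: 7 4-[2-[2-[methoxy(methyl)amino]-2-oxoethyl]-1,3-dioxolan-2-yl]but-2-ynoic acid; 8 non-1-yne
Product: 9 4-[2-(2-oxoundec-3-yn-1-yl)-1,3-dioxolan-2-yl]but-2-ynoic acid
Conditions: 8, n-BuLi, THF, −78 °C (3 equiv of acetylide); then 7, −78 to 0 °C; cold 1 M HCl to pH 3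
Reagents that add atoms: none
Why: Weinreb ketone synthesis: the first equivalent of lithium acetylide deprotonates the acid, whose carboxylate is inert to further acetylide, and the next adds to the N-methoxy-N-methylamide to give a chelated adduct that releases the ynone only on work-up, so a second addition is excluded.

Step 6
Reactants: 9 4-[2-(2-oxoundec-3-yn-1-yl)-1,3-dioxolan-2-yl]but-2-ynoic acid
Product: 10 benzyl 4-[2-(2-oxoundec-3-yn-1-yl)-1,3-dioxolan-2-yl]but-2-ynoate
Conditions: BnBr, KHCO3 (1.1 equiv), DMF, 0 °C to rt
Reagents that add atoms: benzyl bromide, BrCc1ccccc1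
Why: SN2 O-alkylation of the carboxylate; hydrogen carbonate is too weak a base to enolise the ynone or to isomerise the ynoate, and the acid is esterified without storage.

Step 7
Reactants: 11 methyl acetoacetate
Product: 12 methyl 3-(trimethylsilyloxy)but-2-enoate
Conditions: Me3SiCl, Et3N, hexane, rt; filtration, distillation
Reagents that add atoms: chlorotrimethylsilane, C[Si](C)(C)Cl
Why: O-silylation of the enol of a β-keto ester (silyl enol ether formation); the double-bond geometry is of no consequence for what follows.

Step 8
Reactants: 12 methyl 3-(trimethylsilyloxy)but-2-enoate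
Product: 13 1-methoxy-1,3-bis(trimethylsilyloxy)buta-1,3-diene
Conditions: LiN(iPr)2, THF, −78 °C; then Me3SiCl, −78 °C to rt; distillation
Reagents that add atoms: chlorotrimethylsilane, C[Si](C)(C)Cl
Why: γ-Deprotonation of the silyl dienol ether ester and O-silylation of the resulting ester enolate (silyl ketene acetal formation) should give the 1,3-bis(silyloxy)diene, which is used freshly distilled.

Step 9
Reactants: 10 benzyl 4-[2-(2-oxoundec-3-yn-1-yl)-1,3-dioxolan-2-yl]but-2-ynoate; 13 1-methoxy-1,3-bis(trimethylsilyloxy)buta-1,3-diene (two equivalents react, excess used)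
Product: 15 benzyl 2-[[2-[2-(2-heptyl-4,6-dihydroxyphenyl)-2-oxoethyl]-1,3-dioxolan-2-yl]methyl]-4,6-dihydroxybenzoate, via bis(cyclohexa-1,4-diene) cycloadduct 14 (not isolated)
Conditions: 13 (5 equiv, in portions), toluene, 110 °C, sealed tube; then citric acid, MeOH, 0 °C to rt
Reagents that add atoms: none
Why: Each acetylenic carbonyl unit of 10 is an electron-poor dienophile and 13 is a 1,1,3-trioxygenated diene, so two normal-demand Diels–Alder additions (concerted but strongly asynchronous, or conjugate addition followed by closure, with the same outcome) should give the bis(cyclohexa-1,4-diene) 14. The closest known reaction type is the benzannulation of 1-alkoxy-1,3-bis(silyloxy)butadienes with ynones and alk-2-ynoates to 6-substituted 2,4-dihydroxybenzoyl compounds, run here at both ends of one chain. Ring A is closed by an intermolecular [4+2] cycloaddition that forms C5–C6 and C4a–C8a, and ring C by a second [4+2] cycloaddition that forms C1'–C6' and C2'–C3'; both are six-membered carbocycles. In each ring the carbon bearing methoxy and silyloxy groups then loses methanol, and methanolysis of the silyl ethers under weak acid leaves the two resorcinols of 15 with the dioxolane intact. No stereocentre is created in 15, because the two transient ketal carbons of 14 become aromatic. The step needs one regiochemistry, which the polarisation of both partners secures: the unsubstituted CH2 terminus of 13, its most nucleophilic carbon, bonds to the β-carbon of the ynone and of the ynoate (C5 and C1'), which places the ketene-acetal oxygen at C8a and C3' beside the acyl-bearing carbons. It also needs both alkynes to react: the dioxolane keeps the two dienophiles unconjugated and prevents a free 1,3-diketone, and excess diene with prolonged heating should carry the less activated ynoate after the ynone has reacted.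

Step 10
Reactants: 15 benzyl 2-[[2-[2-(2-heptyl-4,6-dihydroxyphenyl)-2-oxoethyl]-1,3-dioxolan-2-yl]methyl]-4,6-dihydroxybenzoate
Product: 17 benzyl 2-[(5-heptyl-2,7-dihydroxy-4-oxo-3,4-dihydro-2H-chromen-2-yl)methyl]-4,6-dihydroxybenzoate (racemic), via open-chain 1,3-diketone 16 (not isolated)
Conditions: 1 M aq. HCl, THF, 0 °C to rt
Reagents that add atoms: water, O
Why: Acid-catalysed ketal hydrolysis; in 16 the phenol ortho to the aryl ketone adds to the freed C2 carbonyl (6-exo-trig hemiketalisation) to give the 2-hydroxychromanone, racemic at C2 because nothing chiral is present; the benzyl ester keeps the carboxyl from decarboxylating or adding to C2, and cold, water-rich, dilute acid should let water trap C2 faster than C3 loses a proton toward the chromone.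

Step 11
Reactants: 17 benzyl 2-[(5-heptyl-2,7-dihydroxy-4-oxo-3,4-dihydro-2H-chromen-2-yl)methyl]-4,6-dihydroxybenzoate (racemic)
Product: 18 2-[(5-heptyl-2,7-dihydroxy-4-oxo-3,4-dihydro-2H-chromen-2-yl)methyl]-4,6-dihydroxybenzoic acid (racemic)
Conditions: H2 (1 atm), Pd/C (10%), EtOAc, rt
Reagents that add atoms: none
Why: Hydrogenolysis of a benzyl ester under neutral conditions; the electron-rich aryl ketone, the hemiketal and the phenols should not be reduced at 1 atm and room temperature.

Step 12
Reactants: 18 2-[(5-heptyl-2,7-dihydroxy-4-oxo-3,4-dihydro-2H-chromen-2-yl)methyl]-4,6-dihydroxybenzoic acid (racemic); 19 N,N-dimethyl-1-phenylethanamine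
Product: 21 N,N-dimethyl-1-phenylethanaminium 2-[[(2R)-5-heptyl-2,7-dihydroxy-4-oxo-3,4-dihydro-2H-chromen-2-yl]methyl]-4,6-dihydroxybenzoate, via open-chain diketo acid 20 (not isolated)
Conditions: 19 (1.0 equiv, enantiomer chosen to crystallise the (2R)-salt), MeCN–EtOAc, 40 °C to rt, slurry ageing; filtration
Reagents that add atoms: none
Why: Proposed new method: one equivalent of the tertiary amine 19 forms the two diastereomeric carboxylate salts, the less soluble one crystallises, and the C2 epimer left in solution is converted into it by base-promoted ring-chain tautomerism through the achiral diketone form 20, so that C2 is set (R) under lattice control by the appropriate amine enantiomer; a tertiary amine is chosen because it cannot condense with the diketone; the closest known reaction type is the crystallisation-induced diastereomer transformation of racemising carboxylic acids as chiral amine salts, together with the crystallisation of single anomers of mutarotating hemiacetals.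

Step 13
Reactants: 21 N,N-dimethyl-1-phenylethanaminium 2-[[(2R)-5-heptyl-2,7-dihydroxy-4-oxo-3,4-dihydro-2H-chromen-2-yl]methyl]-4,6-dihydroxybenzoate
Product: 22 2-[[(2R)-5-heptyl-2,7-dihydroxy-4-oxo-3,4-dihydro-2H-chromen-2-yl]methyl]-4,6-dihydroxybenzoic acid
Conditions: EtOAc, 0.5 M aq. HCl, 0 °C, brief; Na2SO4; evaporation below 10 °C to a solid
Reagents that add atoms: none
Why: Acid–base partition of an ammonium carboxylate; no bond at C2 is touched, and cold, brief handling with isolation as a solid should keep ring opening, the only path to racemisation, slow.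

## Compound list

1 | but-3-ynoic acid | C#CCC(=O)O | starting material
2 | 2,2-dimethyl-1,3-dioxane-4,6-dione (Meldrum's acid) | CC1(C)OC(=O)CC(=O)O1 | starting material
3 | 5-(1-hydroxybut-3-yn-1-ylidene)-2,2-dimethyl-1,3-dioxane-4,6-dione | C#CCC(O)=C1C(=O)OC(C)(C)OC1=O | intermediate (not isolated)
4 | methyl 3-oxohex-5-ynoate | C#CCC(=O)CC(=O)OC | intermediate
5 | methyl 2-[2-(prop-2-yn-1-yl)-1,3-dioxolan-2-yl]acetate | C#CCC1(CC(=O)OC)OCCO1 | intermediate
6 | N-methoxy-N-methyl-2-[2-(prop-2-yn-1-yl)-1,3-dioxolan-2-yl]acetamide | C#CCC1(CC(=O)N(C)OC)OCCO1 | intermediate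
7 | 4-[2-[2-[methoxy(methyl)amino]-2-oxoethyl]-1,3-dioxolan-2-yl]but-2-ynoic acid | CON(C)C(=O)CC1(CC#CC(=O)O)OCCO1 | intermediate
8 | non-1-yne | CCCCCCCC#C | starting material
9 | 4-[2-(2-oxoundec-3-yn-1-yl)-1,3-dioxolan-2-yl]but-2-ynoic acid | CCCCCCCC#CC(=O)CC1(CC#CC(=O)O)OCCO1 | intermediate
10 | benzyl 4-[2-(2-oxoundec-3-yn-1-yl)-1,3-dioxolan-2-yl]but-2-ynoate | CCCCCCCC#CC(=O)CC1(CC#CC(=O)OCc2ccccc2)OCCO1 | intermediate
11 | methyl acetoacetate | CC(=O)CC(=O)OC | starting material
12 | methyl 3-(trimethylsilyloxy)but-2-enoate (double-bond geometry not specified) | COC(=O)C=C(C)O[Si](C)(C)C | intermediate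
13 | 1-methoxy-1,3-bis(trimethylsilyloxy)buta-1,3-diene (geometry at C1=C2 not specified) | COC(O[Si](C)(C)C)=CC(O[Si](C)(C)C)=C | intermediate
14 | benzyl 2-[[2-[2-[2-heptyl-6-methoxy-4,6-bis(trimethylsilyloxy)cyclohexa-1,4-dien-1-yl]-2-oxoethyl]-1,3-dioxolan-2-yl]methyl]-6-methoxy-4,6-bis(trimethylsilyloxy)cyclohexa-1,4-diene-1-carboxylate (mixture of stereoisomers at the two ring ketal carbons) | CCCCCCCC1=C(C(=O)CC2(CC3=C(C(=O)OCc4ccccc4)C(OC)(O[Si](C)(C)C)C=C(O[Si](C)(C)C)C3)OCCO2)C(OC)(O[Si](C)(C)C)C=C(O[Si](C)(C)C)C1 | intermediate (not isolated)
15 | benzyl 2-[[2-[2-(2-heptyl-4,6-dihydroxyphenyl)-2-oxoethyl]-1,3-dioxolan-2-yl]methyl]-4,6-dihydroxybenzoate | CCCCCCCc1cc(O)cc(O)c1C(=O)CC1(Cc2cc(O)cc(O)c2C(=O)OCc2ccccc2)OCCO1 | intermediate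
16 | benzyl 2-[4-(2-heptyl-4,6-dihydroxyphenyl)-2,4-dioxobutyl]-4,6-dihydroxybenzoate | CCCCCCCc1cc(O)cc(O)c1C(=O)CC(=O)Cc1cc(O)cc(O)c1C(=O)OCc1ccccc1 | intermediate (not isolated)
17 | benzyl 2-[(5-heptyl-2,7-dihydroxy-4-oxo-3,4-dihydro-2H-chromen-2-yl)methyl]-4,6-dihydroxybenzoate (racemic) | CCCCCCCc1cc(O)cc2c1C(=O)CC(O)(Cc1cc(O)cc(O)c1C(=O)OCc1ccccc1)O2 | intermediate
18 | 2-[(5-heptyl-2,7-dihydroxy-4-oxo-3,4-dihydro-2H-chromen-2-yl)methyl]-4,6-dihydroxybenzoic acid (racemic) | CCCCCCCc1cc(O)cc2c1C(=O)CC(O)(Cc1cc(O)cc(O)c1C(=O)O)O2 | intermediate
19 | N,N-dimethyl-1-phenylethanamine (one enantiomer, drawn without its configuration here and in 21) | CC(N(C)C)c1ccccc1 | starting material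
20 | 2-[4-(2-heptyl-4,6-dihydroxyphenyl)-2,4-dioxobutyl]-4,6-dihydroxybenzoic acid (open-chain tautomer, present in solution as its ammonium salt) | CCCCCCCc1cc(O)cc(O)c1C(=O)CC(=O)Cc1cc(O)cc(O)c1C(=O)O | intermediate (not isolated)
21 | N,N-dimethyl-1-phenylethanaminium 2-[[(2R)-5-heptyl-2,7-dihydroxy-4-oxo-3,4-dihydro-2H-chromen-2-yl]methyl]-4,6-dihydroxybenzoate | CCCCCCCc1cc(O)cc2c1C(=O)C[C@@](O)(Cc1cc(O)cc(O)c1C(=O)[O-])O2.CC([NH+](C)C)c1ccccc1 | intermediate
22 | 2-[[(2R)-5-heptyl-2,7-dihydroxy-4-oxo-3,4-dihydro-2H-chromen-2-yl]methyl]-4,6-dihydroxybenzoic acid | CCCCCCCc1cc(O)cc2c1C(=O)C[C@@](O)(Cc1cc(O)cc(O)c1C(=O)O)O2 | target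

## Step count and risks

Total: 13 steps; steps 7 and 8 are a two-step side branch to the diene. Longest linear sequence: 11 steps (steps 1–6 and 9–13).

**Step 12 (proposed new method).**
- What may go wrong: the two diastereomeric salts may co-crystallise or form a solid solution, so the lattice does not discriminate. Ring-chain equilibration in the mother liquor may be too slow to feed the crystallising epimer. Prolonged ageing in the presence of base may let the open form drift toward dehydration.
- Fallback (known chemistry): separate the enantiomers of 18 by preparative chromatography on an immobilised cellulose tris(3,5-dimethylphenylcarbamate) stationary phase, below ambient temperature, with an acidified non-basic eluent. The unwanted enantiomer is re-equilibrated by gentle warming and recycled. The fallback sets out from 18 and returns at 22, bypassing 21 and step 13; it makes no new compound.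

**Step 9 (key step).**
- What may go wrong: annulation may be incomplete at the ynoate end, because the β-branched, less activated ynoate adds the diene more slowly than the acyclic diene decomposes thermally or loses silyl groups to adventitious moisture. Only ring A would then form.
- Fallback: replace the acyclic diene by the thermally robust cyclic diene 5,5-dimethyl-1,3-bis(trimethylsilyloxy)cyclohexa-1,3-diene F1, made by double silylation of 5,5-dimethylcyclohexane-1,3-dione. Heating 10 with excess F1 without solvent at about 140–150 °C should give Diels–Alder addition with the same orientation (CH terminus to the β-carbon), followed in the same pot by cycloreversion with loss of 2-methylpropene. The product is benzyl 2-[[2-[2-[2-heptyl-4,6-bis(trimethylsilyloxy)phenyl]-2-oxoethyl]-1,3-dioxolan-2-yl]methyl]-4,6-bis(trimethylsilyloxy)benzoate F2. Methanolysis of F2 with citric acid gives 15. The same four bonds form and the same two rings close. The fallback sets out from 10 and returns at 15.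

**Step 1.**
- What may go wrong: base-induced propargyl-to-allenyl isomerisation during acyl activation, and isomerisation or cycloisomerisation of the propargyl ketone during methanolysis and handling before it is ketalised.
- Fallback: make the alkyne only after the ketal is in place.
  - The dianion of methyl acetoacetate 11 (NaH, then n-BuLi) is alkylated at the γ-carbon with benzyl chloromethyl ether to give methyl 5-(benzyloxy)-3-oxopentanoate F3.
  - Ketalisation as in step 2 gives methyl 2-[2-[2-(benzyloxy)ethyl]-1,3-dioxolan-2-yl]acetate F4.
  - Hydrogenolysis (H2, Pd/C) gives methyl 2-[2-(2-hydroxyethyl)-1,3-dioxolan-2-yl]acetate F5.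
  - Dess–Martin oxidation gives methyl 2-[2-(2-oxoethyl)-1,3-dioxolan-2-yl]acetate F6.
  - Ohira–Bestmann homologation (dimethyl (1-diazo-2-oxopropyl)phosphonate, K2CO3, MeOH) converts the aldehyde into the terminal alkyne 5.
  
  The fallback sets out from 11 and returns at 5; no propargyl ketone is ever present.

**Step 10.**
- What may go wrong: irreversible loss of water, or of the diol from the intermediate mixed ketal, across C2–C3 once the C8a oxygen has closed on C2, giving the chromone instead of the hemiketal.
- Fallback: block the phenols during the acidic step.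
  - Compound 15 is silylated (t-BuMe2SiCl, imidazole, DMF) to benzyl 2-[[2-[2-[2,4-bis(tert-butyldimethylsilyloxy)-6-heptylphenyl]-2-oxoethyl]-1,3-dioxolan-2-yl]methyl]-4,6-bis(tert-butyldimethylsilyloxy)benzoate F7.
  - Aqueous acid hydrolyses the ketal of F7 to benzyl 2-[4-[2,4-bis(tert-butyldimethylsilyloxy)-6-heptylphenyl]-2,4-dioxobutyl]-4,6-bis(tert-butyldimethylsilyloxy)benzoate F8. With the C8a oxygen blocked, F8 cannot cyclise, so no chromone can form.
  - Buffered fluoride (Bu4NF, AcOH, THF, 0 °C) frees the phenols under near-neutral conditions, and the hemiketal 17 closes.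
  
  The fallback sets out from 15 and returns at 17.

**Step 5.**
- What may go wrong: incomplete addition because the lithium carboxylate of 7 aggregates or precipitates at low temperature, or competing attack of the acetylide on the alkynoate unit.
- Fallback: reverse the order. The alkyne-terminated amide 6 is treated with lithium non-1-ynide (2.2 equiv, THF, −78 to 0 °C) to give 1-[2-(prop-2-yn-1-yl)-1,3-dioxolan-2-yl]undec-3-yn-2-one F9. F9 is then carboxylated (AgI, Cs2CO3, CO2, DMF) and benzylated in the same pot with benzyl bromide to give 10. The fallback sets out from 6 and returns at 10, bypassing 7 and 9. Its cost is that the carbonate base now meets the enolisable ynone.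

## Further compounds

F0 | step 12 | none | none
F1 | step 9 | 5,5-dimethyl-1,3-bis(trimethylsilyloxy)cyclohexa-1,3-diene | CC1(C)CC(O[Si](C)(C)C)=CC(O[Si](C)(C)C)=C1
F2 | step 9 | benzyl 2-[[2-[2-[2-heptyl-4,6-bis(trimethylsilyloxy)phenyl]-2-oxoethyl]-1,3-dioxolan-2-yl]methyl]-4,6-bis(trimethylsilyloxy)benzoate | CCCCCCCc1cc(O[Si](C)(C)C)cc(O[Si](C)(C)C)c1C(=O)CC1(Cc2cc(O[Si](C)(C)C)cc(O[Si](C)(C)C)c2C(=O)OCc2ccccc2)OCCO1
F3 | step 1 | methyl 5-(benzyloxy)-3-oxopentanoate | COC(=O)CC(=O)CCOCc1ccccc1
F4 | step 1 | methyl 2-[2-[2-(benzyloxy)ethyl]-1,3-dioxolan-2-yl]acetate | COC(=O)CC1(CCOCc2ccccc2)OCCO1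
F5 | step 1 | methyl 2-[2-(2-hydroxyethyl)-1,3-dioxolan-2-yl]acetate | COC(=O)CC1(CCO)OCCO1
F6 | step 1 | methyl 2-[2-(2-oxoethyl)-1,3-dioxolan-2-yl]acetate | COC(=O)CC1(CC=O)OCCO1
F7 | step 10 | benzyl 2-[[2-[2-[2,4-bis(tert-butyldimethylsilyloxy)-6-heptylphenyl]-2-oxoethyl]-1,3-dioxolan-2-yl]methyl]-4,6-bis(tert-butyldimethylsilyloxy)benzoate | CCCCCCCc1cc(O[Si](C)(C)C(C)(C)C)cc(O[Si](C)(C)C(C)(C)C)c1C(=O)CC1(Cc2cc(O[Si](C)(C)C(C)(C)C)cc(O[Si](C)(C)C(C)(C)C)c2C(=O)OCc2ccccc2)OCCO1
F8 | step 10 | benzyl 2-[4-[2,4-bis(tert-butyldimethylsilyloxy)-6-heptylphenyl]-2,4-dioxobutyl]-4,6-bis(tert-butyldimethylsilyloxy)benzoate | CCCCCCCc1cc(O[Si](C)(C)C(C)(C)C)cc(O[Si](C)(C)C(C)(C)C)c1C(=O)CC(=O)Cc1cc(O[Si](C)(C)C(C)(C)C)cc(O[Si](C)(C)C(C)(C)C)c1C(=O)OCc1ccccc1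
F9 | step 5 | 1-[2-(prop-2-yn-1-yl)-1,3-dioxolan-2-yl]undec-3-yn-2-one | CCCCCCCC#CC(=O)CC1(CC#C)OCCO1
A1 | alternative 1 | 6-[5-[7-(benzyloxy)-5-heptyl-4-oxo-4H-chromen-2-yl]-2,4-dioxopentyl]-2,2-dimethyl-4H-1,3-dioxin-4-one | CCCCCCCc1cc(OCc2ccccc2)cc2OC(CC(=O)CC(=O)CC3=CC(=O)OC(C)(C)O3)=CC(=O)c12
A2 | alternative 1 | 5-[(7-benzyloxy-5-heptyl-4-oxo-4H-chromen-2-yl)methyl]-7-hydroxy-2,2-dimethyl-4H-1,3-benzodioxin-4-one | CCCCCCCc1cc(OCc3ccccc3)cc2c1C(=O)C=C(Cc1cc(O)cc4OC(C)(C)OC(=O)c14)O2
A3 | alternative 2 | 2,4-bis(benzyloxy)-1-iodobenzene | Ic1ccc(OCc2ccccc2)cc1OCc1ccccc1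
A4 | alternative 2 | 1-iodoheptane | CCCCCCCI
A5 | alternative 2 | benzyl 2,4-bis(benzyloxy)-6-[(2-ethynyl-1,3-dioxolan-2-yl)methyl]benzoate | C#CC1(Cc2cc(OCc3ccccc3)cc(OCc3ccccc3)c2C(=O)OCc2ccccc2)OCCO1
A6 | alternative 2 | benzyl 2,4-bis(benzyloxy)-6-[[2-[(2,4-bis(benzyloxy)-6-heptylphenyl)ethynyl]-1,3-dioxolan-2-yl]methyl]benzoate | CCCCCCCc1cc(OCc2ccccc2)cc(OCc2ccccc2)c1C#CC1(Cc2cc(OCc3ccccc3)cc(OCc3ccccc3)c2C(=O)OCc2ccccc2)OCCO1
A7 | alternative 3 | 3,5-bis(benzyloxy)-2-(trimethylsilyl)phenyl trifluoromethanesulfonate | C[Si](C)(C)c1c(OS(=O)(=O)C(F)(F)F)cc(OCc2ccccc2)cc1OCc1ccccc1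
A8 | alternative 3 | benzyl 2-[7-(benzyloxy)-5-heptyl-4-oxo-4H-chromen-2-yl]acetate | CCCCCCCc1cc(OCc2ccccc2)cc2OC(CC(=O)OCc3ccccc3)=CC(=O)c12
A9 | alternative 3 | benzyl 2,4-bis(benzyloxy)-6-[[7-(benzyloxy)-5-heptyl-4-oxo-4H-chromen-2-yl]methyl]benzoate | CCCCCCCc1cc(OCc3ccccc3)cc2c1C(=O)C=C(Cc1cc(OCc3ccccc3)cc(OCc3ccccc3)c1C(=O)OCc1ccccc1)O2
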